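The data stem from a simulated flask on assumed constants; noise was put on by code.

The south-west run, charged with 3 M of X, read E 18% and D 51% at 5.00 d, then E 22% and D 53% at 15.0 d. The north flask, at 1.5 M, is the one asked about.

| flask | X | remark | time |
|---|---|---|---|
| north | 1.5 M | the very flask that is asked about, followed so far |  |
| south-west | 3 M | run made earlier |  |
| flask | 1.5 M |  | 15 d |

- north (time / d: E / %, D / %): 0.500: 27, 21; 1.67: 18, 44; 2.50: 19, 48; 4.00: 18, 49; 6.00: 16, 52; 8.00: 18, 52
- south-west (time / d: E / %, D / %): 2.50: 18, 44; 5.00: 18, 51; 8.00: 17, 51; 10.0: 21, 52; 12.0: 17, 51; 15.0: 22, 53

(each reading ± 2 percentage points)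

- which holds at 15 d: what has brought the reaction to rest, or that it has not come to rest (forward and back rates have come level / all of X has reacted / it is still moving)
- amount of E at 15 d, in percent of the X charged
- amount of D at 15 d, in percent of the X charged

- the numbers in the tables scatter with a standard deviation of 2 percentage points
- candidate steps: X <-> E; X <-> D; E <-> D; X <-> Q
- the reaction counts as stopped when no species that holds the X changes by six tenths of a point or more over the second half of the time

Two people dispute the north flask. The drainer holds that E is a stage on the way to D, and the north run seems to agree: E fell from 27% at 0.500 d to 18% at 1.67 d, while D rose from 21% to 44%. The balancer grants that stretch as kinetic control. The drainer then takes the plateau as the large term and computes only the correction: D gained 2 percentage points over the late south-west readings, so north D, at 52% by 8.00 d, should reach 54.0%.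

The balancer answers that a gain of that size beside a scatter of 2 points is no trend, and that E read 4 points higher, not lower, at the end of the same readings, which shows no drain. Each candidate step turns one molecule into one, so at a balance [D]/[E] is a ratio of constants with no charge in it, and the two runs may be pooled. My own reckoning takes north from 6.00 d and south-west from 5.00 d: E 18.4%, D 51.7%. Their quotient reads 2.81, the rest ratio, [D]/[E] once neither moves.

The forecast stands with the balancer, saying the shared plateau “points to a true equilibrium rather than exhausted X”. Its call at 15 d is that forward and back rates have come level, with E 18.3% (16.8% to 20%) and D 52% (50.5% to 54%), not quite my means.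

At 15 d in the flask, forward and back rates have come level: E stands at 18.5% and D at 52.0%, below the drainer's 54.0%.

X ⇌ E (K = 0.890, k = 0.110 /h); X ⇌ D (K = 2.50, k = 0.0300 /h); E ⇌ D (k = 0.0260 /h); X ⇌ Q (K = 0.420, k = 0.0750 /h) The largest change of any share over the second half of the time was 0.022 points, smaller than the scatter. The rest ratio 2.81 times that E gives D 52.0%. In the same flask with 0.60 M of X, E stood at 18.5%, so the ratio gives D 52.0%, and D there stood at 52.0%.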